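**Plan**
- Retrosynthesis: the three esters come off first (acetates at C1 and C13, tiglate at C8 with inversion). The butenolide ring then carries oxygen on both carbons next to its tetrasubstituted C7=C11 alkene (C8–C7=C11–C13, a 2-ene-1,4-diol). The C8–O and C13–O bonds are therefore cut together, back to O2 and the diene C8=C7–C11=C13, whose two alkenes are exocyclic on the γ-lactone and so fixed s-cis.
- Further cuts: C12–O6 and C7–C11 (lactonisation, Stille coupling), C6–C7 (acetylide to aldehyde, closing the ten-membered ring), C7≡C8 (one-carbon homologation), C1–C10 (crotylboration). This leaves nerol.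
- Forward order of rings: oxirane (step 8), ten-membered carbocycle (step 10), γ-lactone (step 14), 1,2-dioxine (step 15, opened again in step 16).
- Stereochemistry: C1/C10 come from a catalyst-controlled anti crotylboration and C4/C5 from Sharpless epoxidation of the Z allylic alcohol. C6 comes from chelation-controlled reduction of the epoxy ketone. C8 comes from the face-selective cycloaddition followed by Mitsunobu inversion. The C7=C8 geometry comes from syn hydrostannylation of a ring alkyne.
- Steps 3 and 8 are independent reagent-controlled events, so residual minor enantiomer ends up in diastereomers that chromatography removes.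

Key step: step 15

Remark: germacrane numbering of the target is used for every intermediate (ring C1–C10, C11–C13 on C7, C14 on C10, C15 on C4). A CIP letter can change from one compound to the next through substituent priorities alone, without any change in space.

**Step 1**
Reactants: 1 nerol
Product: 2 neryl acetate
Conditions: Ac2O, Et3N, DMAP (cat.), CH2Cl2, 0 °C to rt
Reagents that add atoms: acetic anhydride, CC(=O)OC(C)=O
Why: O-acylation of a primary alcohol, which protects O6 and lowers the electron density of the C4=C5 alkene for the next step.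

**Step 2**
Reactants: 2 neryl acetate
Product: 4 (2Z)-3-methyl-6-oxohex-2-en-1-yl acetate (C1 aldehyde), via secondary ozonide 3 (not isolated)
Conditions: O3 (1.0 equiv), CH2Cl2, −78 °C; then Me2S, −78 °C to rt
Reagents that add atoms: ozone, [O-][O+]=O
Why: Chemoselective ozonolysis with reductive work-up, in which electrophilic ozone should take the distal trisubstituted alkene before the one deactivated by the allylic acetoxy group.

**Step 3**
Reactants: 4 C1 aldehyde; 5 (E)-crotylboronic acid pinacol ester
Product: 7 (2Z,6S,7R)-6-hydroxy-3,7-dimethylnona-2,8-dien-1-yl acetate (1S,10R in target numbering), via pinacol borate ester 6 (not isolated)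
Conditions: (R)-3,3'-bis(2,4,6-triisopropylphenyl)-1,1'-binaphthyl-2,2'-diyl hydrogen phosphate (5 mol %), 4 Å MS, toluene, −30 °C; then H2O
Reagents that add atoms: none
Why: Chiral phosphoric acid-catalysed crotylboration through a closed chair transition state, in which the E-crotyl geometry fixes the anti C1/C10 relation and the (R)-catalyst directs attack to the Re face of the aldehyde, giving 1S,10R.

**Step 4**
Reactants: 7 homoallylic alcohol
Product: 8 tert-butyldimethylsilyl ether of 7
Conditions: TBSCl, imidazole, DMF, rt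
Reagents that add atoms: tert-butyldimethylsilyl chloride, CC(C)(C)[Si](C)(C)Cl
Why: Standard silyl ether formation, giving a C1 protecting group that survives base, hydride, palladium and singlet oxygen.

**Step 5**
Reactants: 8 silyl ether
Product: 10 (2Z,6S,7R)-6-(tert-butyldimethylsilyloxy)-9-hydroxy-3,7-dimethylnon-2-en-1-yl acetate (C8 alcohol), via B-alkyl-9-BBN adduct 9 (not isolated)
Conditions: 9-BBN, THF, 0 °C to rt; then 30 % H2O2, aq. NaOAc, 0 °C to rt
Reagents that add atoms: hydrogen peroxide, OO
Why: Hydroboration–oxidation, in which 9-BBN adds anti-Markovnikov to the monosubstituted alkene far faster than to the trisubstituted C4=C5 alkene and the acetate-buffered peroxide spares the ester.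

**Step 6**
Reactants: 10 C8 alcohol
Product: 11 (2Z,6S,7R)-6-(tert-butyldimethylsilyloxy)-3,7-dimethyl-9-oxonon-2-en-1-yl acetate (C8 aldehyde)
Conditions: Dess–Martin periodinane, CH2Cl2, rt
Reagents that add atoms: none
Why: Dess–Martin oxidation stops at the aldehyde and touches neither the alkene nor the protecting groups.

**Step 7**
Reactants: 11 C8 aldehyde; 12 dimethyl (1-diazo-2-oxopropyl)phosphonate
Product: 14 (2Z,6S,7R)-6-(tert-butyldimethylsilyloxy)-3,7-dimethyldec-2-en-9-yn-1-ol, via alkynyl acetate 13 (not isolated)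
Conditions: K2CO3, MeOH, 0 °C to rt
Reagents that add atoms: none
Why: Ohira–Bestmann homologation adds C7 as a terminal alkyne carbon, the aldehyde has no stereocentre at its α carbon, and the same carbonate/methanol medium removes the allylic acetate by transesterification.

**Step 8**
Reactants: 14 alkynyl allylic alcohol
Product: 15 (1S,4R,5S,10R)-4,5-epoxy alcohol [(2S,3R)-3-methyl-3-substituted oxiran-2-yl]methanol
Conditions: Ti(OiPr)4 (10 mol %), L-(+)-diethyl tartrate (12 mol %), t-BuOOH, 4 Å MS, CH2Cl2, −20 °C
Reagents that add atoms: tert-butyl hydroperoxide, CC(C)(C)OO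
Why: Sharpless asymmetric epoxidation, in which the L-(+)-tartrate catalyst delivers oxygen to the same face as it does for nerol itself, setting 4R,5S with C3 and C6 cis on the oxirane and leaving the alkyne untouched.

**Step 9**
Reactants: 15 epoxy alcohol
Product: 16 (1S,4R,5R,10R)-4,5-epoxy-6-aldehyde (no spatial change at C5)
Conditions: Dess–Martin periodinane, pyridine, CH2Cl2, 0 °C to rt
Reagents that add atoms: none
Why: Pyridine-buffered Dess–Martin oxidation is a routine way from 2,3-epoxy alcohols to configurationally stable epoxy aldehydes.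

**Step 10**
Reactants: 16 alkynyl epoxy aldehyde
Product: 17 (1S,4R,5S,10R)-1-(tert-butyldimethylsilyloxy)-4,5-epoxy-4,10-dimethylcyclodec-7-yn-6-ol (both C6 epimers)
Conditions: LiN(SiMe3)2 (1.5 equiv), THF (0.002 M, slow addition of 16), −78 to 0 °C; then AcOH
Reagents that add atoms: none
Why: Intramolecular 1,2-addition of a lithium acetylide to a non-enolisable aldehyde closes the ten-membered ring at C6–C7, helped by the cis-oxirane turn and the few transannular hydrogens of an alkyne, and the C6 configuration does not matter because step 11 removes it.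

**Step 11**
Reactants: 17 ring propargylic alcohol
Product: 18 (1S,4R,5R,10R)-1-(tert-butyldimethylsilyloxy)-4,5-epoxy-4,10-dimethylcyclodec-7-yn-6-one
Conditions: Dess–Martin periodinane, pyridine, CH2Cl2, 0 °C
Reagents that add atoms: none
Why: Dess–Martin oxidation merges both C6 epimers into one epoxy ynone and polarises the alkyne for regiocontrol in step 12.

**Step 12**
Reactants: 18 epoxy ynone
Product: 19 (1S,4R,5R,10R,7E)-1-(tert-butyldimethylsilyloxy)-4,5-epoxy-4,10-dimethyl-7-(tributylstannyl)cyclodec-7-en-6-one (C6 and C9 cis on the alkene)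
Conditions: Bu3SnH (1.05 equiv, slow addition), Pd(PPh3)4 (3 mol %), THF, 0 °C
Reagents that add atoms: tributyltin hydride, CCCC[SnH](CCCC)CCCC
Why: Palladium-catalysed hydrostannylation of an alkynone puts hydrogen on the β carbon C8 and tin on C7, and its syn course within the ring can only give the alkene with C6 and C9 cis and H8 cis to the C7 substituent.

**Step 13**
Reactants: 19 α-stannyl enone
Product: 20 (1S,4R,5S,6R,10R,7E)-1-(tert-butyldimethylsilyloxy)-4,5-epoxy-4,10-dimethyl-7-(tributylstannyl)cyclodec-7-en-6-ol (C6–O anti to the oxirane oxygen; spatially the 6S arrangement of the target)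
Conditions: Zn(BH4)2, Et2O, −20 °C; then H2O
Reagents that add atoms: none
Why: Chelation-controlled 1,2-reduction of an α,β-epoxy ketone, in which zinc bridges the carbonyl and oxirane oxygens and hydride enters from the side of H5, away from C4, giving the anti (erythro) epoxy alcohol.

**Step 14**
Reactants: 20 stannyl allylic alcohol; 21 methyl 2-bromoacrylate
Product: 23 (1S,4R,5S,6S,10R,7Z)-1-(tert-butyldimethylsilyloxy)-4,5-epoxygermacra-7,11(13)-dien-12,6-olide, via hydroxy dienoate 22 (not isolated)
Conditions: Pd(PPh3)4 (10 mol %), Cu(O2CC4H3S) (1.5 equiv), [NBu4][O2PPh2] (1.5 equiv), DMF, rt; then PPTS (cat.), CH2Cl2, rt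
Reagents that add atoms: none
Why: Copper-assisted Stille coupling forms C7–C11 with retention of the alkene geometry under fluoride-free conditions suited to hindered stannanes, and the C6 hydroxyl, held next to the ester by two sp2 carbons, then closes the five-membered lactone by transesterification.

**Step 15**
Reactants: 23 dienyl lactone
Product: 24 (1S,4R,5S,6S,8R,10R)-1-(tert-butyldimethylsilyloxy)-4,5-epoxy-8,13-epidioxygermacr-7(11)-en-12,6-olide
Conditions: O2, tetraphenylporphyrin (1 mol %), CH2Cl2 (dilute), −20 °C, white LED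
Reagents that add atoms: dioxygen, O=O
Why: Energy transfer from the excited porphyrin gives singlet oxygen, which adds in a concerted suprafacial [4+2] cycloaddition to C8 and C13, so both C–O bonds form in one event and the π bond moves to C7=C11. The closest known reaction type is the dye-sensitised photooxygenation of 1,3-dienes to 3,6-dihydro-1,2-dioxines, which works best for dienes fixed s-cis such as 1,2-dialkylidene rings. The one new ring, the six-membered dioxine, closes by cycloaddition and ends up fused to the lactone along C7–C11. The one new stereocentre, C8, is controlled by C6: its C5 branch and the rest of the ten-membered ring lie under one face of the flat diene–lactone unit, so oxygen should enter from the face that carries H6, giving 8R, the epimer that step 18 inverts. The step needs [4+2] to win over the ene reaction and over diene dimerisation; the lactone holds both exocyclic alkenes s-cis, the inward position on C8 is a hydrogen, C4–C5 is already an oxirane so no electron-rich alkene is left, and low temperature and dilution hold back dimerisation. The ester on C11 makes the diene less nucleophilic, so long irradiation with a robust sensitiser is planned.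

**Step 16**
Reactants: 24 epidioxide
Product: 25 (1S,4R,5S,6S,8R,10R)-1-(tert-butyldimethylsilyloxy)-4,5-epoxy-8,13-dihydroxygermacr-7(11)-en-12,6-olide
Conditions: thiourea, MeOH (undried), 0 °C to rt
Reagents that add atoms: none
Why: Thiourea reduction of a cyclic peroxide cleaves only the O–O bond under neutral conditions, which keeps C8 intact and avoids base-induced peroxide fragmentation.

**Step 17**
Reactants: 25 8,13-diol
Product: 26 (8R)-13-acetoxy-8-hydroxy derivative of 25
Conditions: Ac2O (1.1 equiv), pyridine, CH2Cl2, 0 °C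
Reagents that add atoms: acetic anhydride, CC(=O)OC(C)=O
Why: Rate-selective acylation, in which the unhindered primary C13 hydroxyl should react well before the secondary ring hydroxyl at C8.

**Step 18**
Reactants: 26 8R alcohol; 27 tiglic acid
Product: 28 (1S,4R,5S,6S,8S,10R)-13-acetoxy-1-(tert-butyldimethylsilyloxy)-4,5-epoxy-8-tigloyloxygermacr-7(11)-en-12,6-olide
Conditions: PPh3, DIAD, toluene, 0 °C to rt
Reagents that add atoms: none
Why: Mitsunobu esterification displaces the activated C8 oxygen by SN2 with clean inversion (8R to 8S), and allylic transposition is blocked because the other allyl terminus C11 is fully substituted.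

**Step 19**
Reactants: 28 silyl ether
Product: 29 (1S,4R,5S,6S,8S,10R)-13-acetoxy-4,5-epoxy-1-hydroxy-8-tigloyloxygermacr-7(11)-en-12,6-olide
Conditions: Et3N·3HF, MeCN, rt to 40 °C
Reagents that add atoms: none
Why: Fluoride desilylation with a nearly neutral HF source, which should leave the oxirane, the three ester groups and the base-sensitive H6 of the butenolide alone.

**Step 20**
Reactants: 29 C1 alcohol
Product: 30 target CNP0287840.1
Conditions: Ac2O, pyridine, DMAP (cat.), CH2Cl2, rt
Reagents that add atoms: acetic anhydride, CC(=O)OC(C)=O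
Why: Acetylation of the only free hydroxyl completes the target without touching any stereocentre.

**Compound list**
1 | nerol | CC(C)=CCC/C(C)=C\CO | starting material
2 | neryl acetate | CC(C)=CCC/C(C)=C\COC(C)=O | intermediate
3 | secondary ozonide of the distal alkene of 2 | CC1(C)OOC(CC/C(C)=C\COC(C)=O)O1 | intermediate
4 | (2Z)-3-methyl-6-oxohex-2-en-1-yl acetate | O=CCC/C(C)=C\COC(C)=O | intermediate
5 | (E)-crotylboronic acid pinacol ester | C/C=C/CB1OC(C)(C)C(C)(C)O1 | starting material
6 | pinacol borate ester of 7 | C=C[C@@H](C)[C@@H](OB1OC(C)(C)C(C)(C)O1)CC/C(C)=C\COC(C)=O | intermediate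
7 | (2Z,6S,7R)-6-hydroxy-3,7-dimethylnona-2,8-dien-1-yl acetate | C=C[C@@H](C)[C@@H](O)CC/C(C)=C\COC(C)=O | intermediate
8 | TBS ether of 7 | C=C[C@@H](C)[C@@H](O[Si](C)(C)C(C)(C)C)CC/C(C)=C\COC(C)=O | intermediate
9 | B-alkyl-9-BBN adduct of 8 | C1CCC2CCCC1B2CC[C@@H](C)[C@@H](O[Si](C)(C)C(C)(C)C)CC/C(C)=C\COC(C)=O | intermediate
10 | C8 primary alcohol | OCC[C@@H](C)[C@@H](O[Si](C)(C)C(C)(C)C)CC/C(C)=C\COC(C)=O | intermediate
11 | C8 aldehyde | O=CC[C@@H](C)[C@@H](O[Si](C)(C)C(C)(C)C)CC/C(C)=C\COC(C)=O | intermediate
12 | dimethyl (1-diazo-2-oxopropyl)phosphonate | CC(=O)C(=[N+]=[N-])P(=O)(OC)OC | starting material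
13 | alkynyl acetate | C#CC[C@@H](C)[C@@H](O[Si](C)(C)C(C)(C)C)CC/C(C)=C\COC(C)=O | intermediate
14 | alkynyl Z allylic alcohol | C#CC[C@@H](C)[C@@H](O[Si](C)(C)C(C)(C)C)CC/C(C)=C\CO | intermediate
15 | (1S,4R,5S,10R)-alkynyl epoxy alcohol | C#CC[C@@H](C)[C@@H](O[Si](C)(C)C(C)(C)C)CC[C@@]1(C)O[C@H]1CO | intermediate
16 | (1S,4R,5R,10R)-alkynyl epoxy aldehyde | C#CC[C@@H](C)[C@@H](O[Si](C)(C)C(C)(C)C)CC[C@@]1(C)O[C@H]1C=O | intermediate
17 | ten-membered epoxy propargylic alcohol, both C6 epimers | OC1C#CC[C@@H](C)[C@@H](O[Si](C)(C)C(C)(C)C)CC[C@@]2(C)O[C@H]21 | intermediate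
18 | ten-membered epoxy ynone | O=C1C#CC[C@@H](C)[C@@H](O[Si](C)(C)C(C)(C)C)CC[C@@]2(C)O[C@H]21 | intermediate
19 | (7E)-7-tributylstannyl epoxy enone | O=C1/C([Sn](CCCC)(CCCC)CCCC)=C\C[C@@H](C)[C@@H](O[Si](C)(C)C(C)(C)C)CC[C@@]2(C)O[C@H]21 | intermediate
20 | (6R,7E)-7-tributylstannyl epoxy allylic alcohol | O[C@H]1/C([Sn](CCCC)(CCCC)CCCC)=C\C[C@@H](C)[C@@H](O[Si](C)(C)C(C)(C)C)CC[C@@]2(C)O[C@H]21 | intermediate
21 | methyl 2-bromoacrylate | C=C(Br)C(=O)OC | starting material
22 | (6S,7Z)-hydroxy dienoate, methyl 2-(ring C7)acrylate | O[C@H]1/C(C(=C)C(=O)OC)=C\C[C@@H](C)[C@@H](O[Si](C)(C)C(C)(C)C)CC[C@@]2(C)O[C@H]21 | intermediate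
23 | (1S,4R,5S,6S,10R,7Z)-1-TBSO-4,5-epoxygermacra-7,11(13)-dien-12,6-olide | C1/C=C2\[C@H](OC(=O)C2=C)[C@@H]2O[C@]2(C)CC[C@H](O[Si](C)(C)C(C)(C)C)[C@@H]1C | intermediate
24 | (8R)-8,13-epidioxy butenolide | C1[C@H]2OOCC3=C2[C@H](OC3=O)[C@@H]2O[C@]2(C)CC[C@H](O[Si](C)(C)C(C)(C)C)[C@@H]1C | intermediate
25 | (8R)-8,13-diol | C1[C@@H](O)C2=C(CO)C(=O)O[C@@H]2[C@@H]3O[C@]3(C)CC[C@H](O[Si](C)(C)C(C)(C)C)[C@@H]1C | intermediate
26 | (8R)-13-acetoxy-8-ol | C1[C@@H](O)C2=C(COC(C)=O)C(=O)O[C@@H]2[C@@H]3O[C@]3(C)CC[C@H](O[Si](C)(C)C(C)(C)C)[C@@H]1C | intermediate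
27 | tiglic acid | C/C=C(\C)C(=O)O | starting material
28 | (8S)-8-tiglate, 13-acetate, 1-TBS ether | C1[C@H](OC(=O)/C(C)=C/C)C2=C(COC(C)=O)C(=O)O[C@@H]2[C@@H]3O[C@]3(C)CC[C@H](O[Si](C)(C)C(C)(C)C)[C@@H]1C | intermediate
29 | (8S)-8-tiglate, 13-acetate, 1-ol | C1[C@H](OC(=O)/C(C)=C/C)C2=C(COC(C)=O)C(=O)O[C@@H]2[C@@H]3O[C@]3(C)CC[C@H](O)[C@@H]1C | intermediate
30 | CNP0287840.1 (1S,4R,5S,6S,8S,10R) | C/C=C(\C)C(=O)O[C@H]1C[C@@H](C)[C@@H](OC(C)=O)CC[C@@]2(C)O[C@H]2[C@H]2OC(=O)C(COC(C)=O)=C12 | target

Total step count: 20. Longest linear sequence: 20 steps, from nerol.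

**Steps most likely to fail**

Step 10, ring closure. Intermolecular addition (oligomerisation) or attack of the amide base on the aldehyde may outrun closure of the strained ring.
- The fallback makes the nucleophile reductively under neutral conditions.
- It sets out from 15, whose alkyne is iodinated (N-iodosuccinimide, AgNO3 cat., acetone) to the iodoalkynyl epoxy alcohol F1.
- Dess–Martin oxidation with pyridine gives the iodoalkynyl epoxy aldehyde F2.
- A Nozaki–Hiyama–Kishi closure (CrCl2, NiCl2 cat., THF, high dilution) forms C6–C7 through an alkynylchromium species that tolerates the aldehyde until it cyclises.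
- The route is rejoined at 17.

Step 15, cycloaddition. The ester on the diene may slow oxygen uptake so far that ene oxidation at C7=C8, dimerisation of the diene or bleaching of the dye takes over.
- The fallback keeps the same two C–O bonds and the same ring closure but changes the oxidation level at C12.
- From 23, DIBAL-H (1 equiv, CH2Cl2, −78 °C) gives the dienyl lactol F3, whose diene is no longer conjugated to a carbonyl.
- Photooxygenation as in step 15 gives the epidioxy lactol F4.
- MnO2 (CH2Cl2, rt) oxidises the now allylic lactol back to the butenolide.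
- The route is rejoined at 24.

Step 18, inversion. The carboxylate must approach C8 from the face turned towards the ten-membered ring, so displacement may be slower than elimination of the activated oxygen or may not occur.
- The fallback inverts by redox.
- From 26, Dess–Martin oxidation gives the 8-ketone F5.
- Luche reduction (NaBH4, CeCl3·7H2O, MeOH, −78 °C) should deliver hydride from the open face that oxygen used in step 15, which pushes the hydroxyl to the inner face and gives the 8S alcohol F6.
- Yamaguchi esterification with 27 (2,4,6-trichlorobenzoyl chloride, Et3N, DMAP, toluene) proceeds with retention.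
- The route is rejoined at 28.

**Further compounds**
F1 | step 10 | iodoalkynyl epoxy alcohol | IC#CC[C@@H](C)[C@@H](O[Si](C)(C)C(C)(C)C)CC[C@@]1(C)O[C@H]1CO
F2 | step 10 | iodoalkynyl epoxy aldehyde | IC#CC[C@@H](C)[C@@H](O[Si](C)(C)C(C)(C)C)CC[C@@]1(C)O[C@H]1C=O
F3 | step 15 | dienyl lactol (C12 epimers) | C1/C=C2\[C@H](OC(O)C2=C)[C@@H]2O[C@]2(C)CC[C@H](O[Si](C)(C)C(C)(C)C)[C@@H]1C
F4 | step 15 | (8R)-8,13-epidioxy lactol (C12 epimers) | C1[C@H]2OOCC3=C2[C@H](OC3O)[C@@H]2O[C@]2(C)CC[C@H](O[Si](C)(C)C(C)(C)C)[C@@H]1C
F5 | step 18 | 13-acetoxy-8-ketone | C1C(=O)C2=C(COC(C)=O)C(=O)O[C@@H]2[C@@H]3O[C@]3(C)CC[C@H](O[Si](C)(C)C(C)(C)C)[C@@H]1C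
F6 | step 18 | (8S)-13-acetoxy-8-ol | C1[C@H](O)C2=C(COC(C)=O)C(=O)O[C@@H]2[C@@H]3O[C@]3(C)CC[C@H](O[Si](C)(C)C(C)(C)C)[C@@H]1C
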